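The plan rests on introducing both angular methyl groups at once. C7 and C11, the adjacent quaternary carbons shared by the six-membered ketone ring and the cyclopentane, lie β and α to the C12 ketone, so they are the two ends of a ring-fusion enone. One operation, a ligand-controlled copper-catalysed conjugate methylation with Me3Al followed by methylation of the aluminium enolate, forms both C–CH3 bonds cis and fixes the absolute configuration. Its precursor is the achiral bicyclic enone 1,2,3,5,6,7-hexahydro-4H-inden-4-one, which already contains both rings. A silicon relay then carries this chirality to C13 and C5, and the arene is joined through propargylation, methylboration and Suzuki coupling.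

Key step: step 3

Remark (labels): C12 is the ring carbonyl carbon, C13 the ring CH beside it, C5 the ring carbinol carbon, C6 the ring CH2, C7 and C11 the methyl-bearing fusion carbons (C7 next to C6, C11 next to C12), and C8 to C10 the cyclopentane CH2 groups. "Lower face" is the face of the two angular methyl groups and "upper face" the opposite one.

Remark (assumption): the hand of the phosphoramidite in step 3 and of BINAP in step 5 is assigned by analogy with simple cyclohexenones; if a first run shows the opposite sense, the antipodal ligand is used.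

Step 1
Reactants: 1 indan-4-ol; 2 iodomethane
Product: 3 4-methoxyindane
Conditions: MeI, K2CO3, acetone, reflux
Reagents that add atoms: iodomethane (2), CI
Why: Williamson ether synthesis (phenoxide SN2 on MeI) converts the phenol into the anisole needed for dissolving-metal reduction.

Step 2
Reactants: 3 4-methoxyindane
Product: 6 1,2,3,5,6,7-hexahydro-4H-inden-4-one, via dihydroanisole 4 (not isolated), via deconjugated enone 5 (not isolated)
Conditions: Li, NH3(l), t-BuOH, THF, −78 → −33 °C; NH4Cl; then 2 M aq. HCl, THF, 50 °C
Reagents that add atoms: water, O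
Why: Birch reduction of the anisole ring (protonation at C3a and C6 of the indane, as for 1-methoxy-2,3-dialkylbenzenes of the tetralin series) should give the 1-methoxycyclohexa-1,4-diene, whose enol ether is hydrolysed by acid to the β,γ-enone that isomerises through its dienol to the thermodynamically preferred tetrasubstituted enone.

Step 3
Reactants: 6 1,2,3,5,6,7-hexahydro-4H-inden-4-one; 7 trimethylaluminium; 2 iodomethane
Product: 9 (3aR,7aR)-3a,7a-dimethyloctahydro-4H-inden-4-one, via dimethylaluminium enolate 8 (not isolated)
Conditions: CuO2CC4H3S (5 mol%), (S,R,R)-phosphoramidite [(S)-binaphthol-derived, N,N-bis((R)-1-phenylethyl)] (10 mol%), Me3Al (2 equiv), Et2O, −30 °C; then MeLi (2 equiv), THF–HMPA, −30 °C; MeI (5 equiv), −30 → 0 °C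
Reagents that add atoms: trimethylaluminium (7), C[Al](C)C; iodomethane (2), CI
Why: Proposed new method: the monovalent copper–methyl species formed from CuO2CC4H3S, the phosphoramidite and Me3Al is expected to bind the C7=C11 π bond of 6, pass through a trivalent copper σ-complex at C7 and form the C7–CH3 bond by reductive elimination, while aluminium on the carbonyl oxygen activates the hindered enone and leaves the C11–C12 dimethylaluminium enolate 8 as a single regioisomer. Conversion of 8 into its lithium aluminate with MeLi should make it nucleophilic enough for C-methylation at C11 by MeI. The closest known reaction types are copper–phosphoramidite additions of Me3Al to β-substituted (trisubstituted) cyclohexenones with trapping of the aluminium enolate, and stoichiometric cuprate addition–enolate alkylation of ring-fusion enones; the fully substituted α- and β-carbons are what goes beyond them. No ring is closed, because 6 already contains both rings and lacks only the two methyl groups. C7 is set by the chiral ligand (enantioface choice in the π-complex) and C11 by the substrate, since MeI can only attack the bicyclic enolate on the face that keeps the hydrindanone cis-fused, the trans-fused transition state being strained, so the second methyl enters cis to the first. The step needs enantioface control, conjugate rather than carbonyl addition and C- rather than O-alkylation; these should be secured by the ligand-accelerated copper pathway at −30 °C, by an enolate that is formed regiospecifically and never equilibrates, and by the soft electrophile MeI.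

Step 4
Reactants: 9 (3aR,7aR)-3a,7a-dimethyloctahydro-4H-inden-4-one
Product: 11 (3aR,7aR)-3a,7a-dimethyl-1,2,3,3a,7,7a-hexahydro-4H-inden-4-one, via trimethylsilyl enol ether 10 (not isolated)
Conditions: LDA, THF, −78 °C; TMSCl; then Pd(OAc)2 (1.1 equiv), MeCN, rt
Reagents that add atoms: none
Why: Saegusa–Ito oxidation: only C13 can be deprotonated (C11 is quaternary) and the divalent palladium enolate can lose hydride only from C5, so the C13=C5 enone should be the single dehydrogenation product and no stereocentre changes.

Step 5
Reactants: 11 (3aR,7aR)-3a,7a-dimethyl-1,2,3,3a,7,7a-hexahydro-4H-inden-4-one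
Product: 12 (3aR,6S,7aR)-6-(dimethylphenylsilyl)-3a,7a-dimethyloctahydro-4H-inden-4-one
Conditions: [Rh(cod)2]OTf (5 mol%), (S)-BINAP (6 mol%), PhMe2Si–Bpin (2 equiv), Et3N, 1,4-dioxane/H2O (10:1), 45 °C
Reagents that add atoms: (dimethylphenylsilyl)boronic acid pinacol ester, C[Si](C)(c1ccccc1)B1OC(C)(C)C(C)(C)O1
Why: Rhodium–BINAP-catalysed asymmetric conjugate silyl transfer from the Si–B reagent (1,4-addition, rhodium enolate protonated by water): the catalyst, not the nearly unbiased substrate, chooses the C5 face, and (S)-BINAP is expected to deliver silicon to the upper face, anti to the angular methyls.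

Step 6
Reactants: 12 (3aR,6S,7aR)-6-(dimethylphenylsilyl)-3a,7a-dimethyloctahydro-4H-inden-4-one; 13 3-bromo-2-methylprop-1-ene
Product: 14 (3aR,5S,6S,7aR)-6-(dimethylphenylsilyl)-3a,7a-dimethyl-5-(2-methylprop-2-en-1-yl)octahydro-4H-inden-4-one
Conditions: LDA, THF, −78 °C; 13, DMPU, −78 → −20 °C; (NaOMe, MeOH, rt if a cis epimer is present)
Reagents that add atoms: 3-bromo-2-methylprop-1-ene (13), CC(=C)CBr
Why: Alkylation of the only possible lithium enolate anti to the bulky C5 silyl group (β-silyl enolate alkylation in the Fleming sense) sets C13 trans to silicon, which is also the diequatorial and more stable arrangement, and because a β-silyl ketone cannot undergo β-elimination any cis epimer can be equilibrated with NaOMe.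

Step 7
Reactants: 14 (3aR,5S,6S,7aR)-6-(dimethylphenylsilyl)-3a,7a-dimethyl-5-(2-methylprop-2-en-1-yl)octahydro-4H-inden-4-one
Product: 15 (3aR,5S,6S,7aR)-6-(dimethylphenylsilyl)-5-(2-hydroxy-2-methylpropyl)-3a,7a-dimethyloctahydro-4H-inden-4-one
Conditions: Co(acac)2 (20 mol%), PhSiH3, O2 (1 atm), THF, rt; aq. Na2S2O3
Reagents that add atoms: dioxygen, O=O
Why: Mukaiyama hydration (cobalt-hydride hydrogen-atom transfer to the 1,1-disubstituted alkene, tertiary radical trapped by O2) should give the Markovnikov tertiary alcohol; the alkene is the only C=C bond at this stage and no stereocentre is formed.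

Step 8
Reactants: 15 (3aR,5S,6S,7aR)-6-(dimethylphenylsilyl)-5-(2-hydroxy-2-methylpropyl)-3a,7a-dimethyloctahydro-4H-inden-4-one
Product: 16 (3aR,5R,6S,7aR)-6-hydroxy-5-(2-hydroxy-2-methylpropyl)-3a,7a-dimethyloctahydro-4H-inden-4-one
Conditions: KBr, AcOOH, NaOAc, AcOH, 0 °C → rt
Reagents that add atoms: peracetic acid, CC(=O)OO
Why: Fleming–Tamao oxidation (bromodesilylation of the phenyl group, then peracid-induced 1,2-shift from silicon to oxygen) converts C5–Si into C5–OH with retention, so the hydroxyl stays on the upper face.

Step 9
Reactants: 16 (3aR,5R,6S,7aR)-6-hydroxy-5-(2-hydroxy-2-methylpropyl)-3a,7a-dimethyloctahydro-4H-inden-4-one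
Product: 17 cyclic C12 methyl ketal of 16 (2,2-dimethyltetrahydrofuran closed from the side-chain oxygen onto C12; ring oxygen on the lower face; OCH3 on the upper face; C5–OH free)
Conditions: PPTS (10 mol%), MeOH, 3 Å molecular sieves, rt
Reagents that add atoms: methanol, CO
Why: Acid-catalysed intramolecular ketalisation (the tertiary hydroxyl closes a five-membered hemiketal on C12 and methanol traps the oxocarbenium ion) masks the C12 carbonyl and the tertiary alcohol in one operation, so that C5 can be oxidised without forming an enolisable 1,3-dione; the new ring is cis-fused at C12–C13, C13 is not touched, and a C12 anomer would serve equally.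

Step 10
Reactants: 17 cyclic C12 methyl ketal of 16
Product: 18 C5 ketone of the cyclic ketal (C13 side-chain carbon on the lower face)
Conditions: Dess–Martin periodinane, NaHCO3, CH2Cl2, 0 °C → rt
Reagents that add atoms: none
Why: Dess–Martin oxidation of the only free secondary alcohol under buffered, non-basic conditions should leave the ketal and C13 (now α to the ketone) untouched; 18 is used without storage.

Step 11
Reactants: 18 C5 ketone of the cyclic ketal; 19 3-bromoprop-1-yne
Product: 20 C5 homopropargylic tertiary alcohol (C5–OH on the lower face; CH2C≡CH on the upper face)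
Conditions: 19, Zn dust (activated), THF, 0 °C → rt; aq. NaHCO3
Reagents that add atoms: 3-bromoprop-1-yne (19), C#CCBr
Why: Zinc Barbier propargylation (the allenylzinc adds through its γ-carbon to give the homopropargylic alcohol) on a conformationally locked ketone: with the C13 substituent equatorial, the chair places C7–CH3 and one C12 oxygen axial on the lower face, so the nucleophile should enter equatorially from the upper face and leave the C5 hydroxyl axial, cis to the angular methyls and to the C13 side chain.

Step 12
Reactants: 20 C5 homopropargylic tertiary alcohol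
Product: 21 trimethylsilyl ether of 20
Conditions: N-(trimethylsilyl)imidazole, CH2Cl2, 40 °C
Reagents that add atoms: N-(trimethylsilyl)imidazole, C[Si](C)(C)n1ccnc1
Why: Silylation of the hindered tertiary alcohol with a powerful, non-acidic silyl donor removes the only proton source that could intercept the alkenylcopper intermediate of the next step.

Step 13
Reactants: 21 trimethylsilyl ether of 20; 2 iodomethane
Product: 22 (E)-alkenyl pinacol boronate (C5–CH2–C(CH3)=CH–Bpin)
Conditions: CuCl (10 mol%), Xantphos (10 mol%), NaOtBu (1.5 equiv), B2pin2 (1.3 equiv), MeI (3 equiv), THF, rt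
Reagents that add atoms: bis(pinacolato)diboron, CC1(C)OB(OC1(C)C)B1OC(C)(C)C(C)(C)O1; iodomethane (2), CI
Why: Copper-catalysed methylboration (syn borylcupration of the terminal alkyne with boron on the terminal carbon, then C-methylation of the alkenylcopper by MeI) should give the trisubstituted alkenylboronate with CH3 and boron cis, which fixes the E geometry of the side chain.

Step 14
Reactants: 23 4-methoxy-2-methylphenol
Product: 24 2-hydroxy-5-methoxy-3-methylbenzaldehyde
Conditions: MgCl2, Et3N, (CH2O)n, MeCN, reflux; aq. HCl
Reagents that add atoms: paraformaldehyde (formaldehyde unit), C=O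
Why: Magnesium phenoxide-directed ortho-formylation (Casnati–Skattebøl) can only occur at C6, the single free ortho position.

Step 15
Reactants: 24 2-hydroxy-5-methoxy-3-methylbenzaldehyde
Product: 25 2-[(tert-butyldimethylsilyl)oxy]-5-methoxy-3-methylbenzaldehyde
Conditions: TBSCl, imidazole, DMF, rt
Reagents that add atoms: tert-butyldimethylsilyl chloride, CC(C)(C)[Si](C)(C)Cl
Why: Standard silylation of the phenol, which must be capped before a benzylic halide is made beside it.

Step 16
Reactants: 25 2-[(tert-butyldimethylsilyl)oxy]-5-methoxy-3-methylbenzaldehyde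
Product: 26 {2-[(tert-butyldimethylsilyl)oxy]-5-methoxy-3-methylphenyl}methanol
Conditions: NaBH4, MeOH, 0 °C; AcOH quench
Reagents that add atoms: none
Why: Borohydride reduction of the aldehyde to the benzylic alcohol at 0 °C, with an acidic quench to prevent silyl migration.

Step 17
Reactants: 26 {2-[(tert-butyldimethylsilyl)oxy]-5-methoxy-3-methylphenyl}methanol
Product: 27 [2-(bromomethyl)-4-methoxy-6-methylphenoxy](tert-butyl)dimethylsilane
Conditions: CBr4, PPh3, CH2Cl2, 0 °C
Reagents that add atoms: carbon tetrabromide, BrC(Br)(Br)Br
Why: Appel bromination of the primary benzylic alcohol under neutral conditions.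

Step 18
Reactants: 22 (E)-alkenyl pinacol boronate; 27 [2-(bromomethyl)-4-methoxy-6-methylphenoxy](tert-butyl)dimethylsilane
Product: 28 fully protected target (C12 methyl ketal; C5–OSiMe3; aryl OTBS)
Conditions: Pd(dppf)Cl2 (5 mol%), K3PO4, THF/H2O (10:1), 60 °C
Reagents that add atoms: none
Why: Suzuki–Miyaura coupling of the alkenylboronate with the benzylic bromide (oxidative addition at the benzylic C–Br bond, transmetalation, reductive elimination) proceeds with retention of alkene geometry and forms the aryl–CH2–CH=C unit.

Step 19
Reactants: 28 fully protected target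
Product: 30 target CNP0190381.3, via phenol ketal 29 (not isolated)
Conditions: TBAF, THF, 0 °C; then 1 M aq. HCl, THF, rt
Reagents that add atoms: water, O
Why: Fluoride cleaves both silyl ethers while C12 is still masked (so no retro-aldol can occur), then mild aqueous acid hydrolyses the mixed ketal to the C12 ketone and the tertiary alcohol without touching any stereocentre; C13 already holds the more stable configuration.

Compound list
1 | indan-4-ol | Oc1cccc2c1CCC2 | starting material
2 | iodomethane | CI | starting material
3 | 4-methoxyindane | COc1cccc2c1CCC2 | intermediate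
4 | 4-methoxy-2,3,3a,6-tetrahydro-1H-indene (racemic) | COC1=CCC=C2CCCC12 | intermediate
5 | 1,2,3,3a,5,6-hexahydro-4H-inden-4-one (racemic) | O=C1CCC=C2CCCC12 | intermediate
6 | 1,2,3,5,6,7-hexahydro-4H-inden-4-one | O=C1CCCC2=C1CCC2 | intermediate
7 | trimethylaluminium | C[Al](C)C | starting material
8 | dimethylaluminium enolate (C11=C12) of the (7aR)-7a-methyl ketone | C[Al](C)OC1=C2CCC[C@]2(C)CCC1 | intermediate
9 | (3aR,7aR)-3a,7a-dimethyloctahydro-4H-inden-4-one | O=C1CCC[C@@]2(C)CCC[C@@]12C | intermediate
10 | trimethylsilyl enol ether (C12=C13) of 9 | C[Si](C)(C)OC1=CCC[C@@]2(C)CCC[C@@]12C | intermediate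
11 | (3aR,7aR)-3a,7a-dimethyl-1,2,3,3a,7,7a-hexahydro-4H-inden-4-one | O=C1C=CC[C@@]2(C)CCC[C@@]12C | intermediate
12 | (3aR,6S,7aR)-6-(dimethylphenylsilyl)-3a,7a-dimethyloctahydro-4H-inden-4-one | O=C1C[C@@H]([Si](C)(C)c2ccccc2)C[C@@]3(C)CCC[C@@]13C | intermediate
13 | 3-bromo-2-methylprop-1-ene | CC(=C)CBr | starting material
14 | (3aR,5S,6S,7aR)-6-(dimethylphenylsilyl)-3a,7a-dimethyl-5-(2-methylprop-2-en-1-yl)octahydro-4H-inden-4-one | O=C1[C@H](CC(C)=C)[C@@H]([Si](C)(C)c2ccccc2)C[C@@]3(C)CCC[C@@]13C | intermediate
15 | (3aR,5S,6S,7aR)-6-(dimethylphenylsilyl)-5-(2-hydroxy-2-methylpropyl)-3a,7a-dimethyloctahydro-4H-inden-4-one | O=C1[C@H](CC(C)(C)O)[C@@H]([Si](C)(C)c2ccccc2)C[C@@]3(C)CCC[C@@]13C | intermediate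
16 | (3aR,5R,6S,7aR)-6-hydroxy-5-(2-hydroxy-2-methylpropyl)-3a,7a-dimethyloctahydro-4H-inden-4-one | O=C1[C@H](CC(C)(C)O)[C@@H](O)C[C@@]2(C)CCC[C@@]12C | intermediate
17 | cyclic C12 methyl ketal of 16 (cis-fused 2,2-dimethyltetrahydrofuran across C12–C13, ring O lower face, OCH3 upper face, C5–OH upper face) | CO[C@@]12OC(C)(C)C[C@@H]1[C@@H](O)C[C@@]3(C)CCC[C@@]23C | intermediate
18 | C5 ketone of the cyclic ketal | CO[C@@]12OC(C)(C)C[C@@H]1C(=O)C[C@@]3(C)CCC[C@@]23C | intermediate
19 | 3-bromoprop-1-yne | C#CCBr | starting material
20 | C5 homopropargylic alcohol of the cyclic ketal (OH lower face, CH2C≡CH upper face) | CO[C@@]12OC(C)(C)C[C@@H]1[C@@](O)(CC#C)C[C@@]3(C)CCC[C@@]23C | intermediate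
21 | trimethylsilyl ether of 20 | CO[C@@]12OC(C)(C)C[C@@H]1[C@@](O[Si](C)(C)C)(CC#C)C[C@@]3(C)CCC[C@@]23C | intermediate
22 | (E)-alkenyl pinacol boronate from 21 | CO[C@@]12OC(C)(C)C[C@@H]1[C@@](O[Si](C)(C)C)(C/C(C)=C/B4OC(C)(C)C(C)(C)O4)C[C@@]3(C)CCC[C@@]23C | intermediate
23 | 4-methoxy-2-methylphenol | COc1ccc(O)c(C)c1 | starting material
24 | 2-hydroxy-5-methoxy-3-methylbenzaldehyde | COc1cc(C)c(O)c(C=O)c1 | intermediate
25 | 2-[(tert-butyldimethylsilyl)oxy]-5-methoxy-3-methylbenzaldehyde | COc1cc(C)c(O[Si](C)(C)C(C)(C)C)c(C=O)c1 | intermediate
26 | {2-[(tert-butyldimethylsilyl)oxy]-5-methoxy-3-methylphenyl}methanol | COc1cc(C)c(O[Si](C)(C)C(C)(C)C)c(CO)c1 | intermediate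
27 | [2-(bromomethyl)-4-methoxy-6-methylphenoxy](tert-butyl)dimethylsilane | COc1cc(C)c(O[Si](C)(C)C(C)(C)C)c(CBr)c1 | intermediate
28 | fully protected target (C12 methyl ketal, C5–OSiMe3, aryl OTBS, E alkene) | CO[C@@]12OC(C)(C)C[C@@H]1[C@@](O[Si](C)(C)C)(C/C(C)=C/Cc4cc(OC)cc(C)c4O[Si](C)(C)C(C)(C)C)C[C@@]3(C)CCC[C@@]23C | intermediate
29 | phenol ketal (both silyl groups removed, C12 methyl ketal intact) | CO[C@@]12OC(C)(C)C[C@@H]1[C@@](O)(C/C(C)=C/Cc4cc(OC)cc(C)c4O)C[C@@]3(C)CCC[C@@]23C | intermediate
30 | (3aR,5R,6R,7aR)-6-hydroxy-6-[(2E)-4-(2-hydroxy-5-methoxy-3-methylphenyl)-2-methylbut-2-en-1-yl]-5-(2-hydroxy-2-methylpropyl)-3a,7a-dimethyloctahydro-4H-inden-4-one (CNP0190381.3) | COc1cc(C)c(O)c(C/C=C(\C)C[C@@]2(O)C[C@@]3(C)CCC[C@@]3(C)C(=O)[C@@H]2CC(C)(C)O)c1 | target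

Total step count: 19.
Longest linear sequence: 15 steps (steps 1 to 13, then 18 and 19); the arene fragment takes steps 14 to 17.

Steps most likely to fail

1. Step 3 (the step marked as a proposed new method). The copper–methyl species may fail to transfer methyl to the tetrasubstituted β-carbon, enantioface discrimination may be poor, or C-methylation of the aluminate enolate may be sluggish. The fallback uses known chemistry and sets out from 6. Me2CuLi (from CuI and MeLi) in Et2O at 0 °C adds to the ring-fusion enone, and the lithium enolate is methylated with MeI in THF–HMPA to give racemic cis-3a,7a-dimethyloctahydro-4H-inden-4-one F1. Reduction with BH3·SMe2 and (S)-2-methyl-CBS-oxazaborolidine turns the two enantiomers into diastereomeric alcohols, (3aR,4R,7aR)-3a,7a-dimethyloctahydro-1H-inden-4-ol F2 and its (3aS,4R,7aS) isomer F3, which are separated by chromatography. Dess–Martin oxidation of F2 gives 9, where the route is rejoined.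

2. Step 11. Facial control in the addition to the C5 ketone may be incomplete, the allenyl/propargyl zinc may add through the wrong terminus, or ZnBr2 may ionise the ketal with loss of the C13 configuration. The fallback sets out from 18 and replaces direct propargylation by epoxide formation and opening. Dimethylsulfonium methylide (Me3SI, KHMDS, THF, −20 °C) adds irreversibly along the equatorial trajectory to give the C5 spiro-epoxide F4 (CH2 on the upper face, oxygen on the lower face). Lithium acetylide–ethylenediamine complex in DMSO at rt then opens the epoxide at its CH2 group and gives 20, where the route is rejoined.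

3. Step 2. Protonation of the arene radical anion at the other ortho/para pair would give a dihydroanisole whose hydrolysis cannot place the double bond at the ring fusion, and over-reduction is also possible. The fallback sets out from 1 and avoids dissolving-metal chemistry. Hydrogenation (H2, Rh on Al2O3, EtOH) gives cis-octahydro-1H-inden-4-ol F5, and oxidation (NaOCl, TEMPO cat., KBr, CH2Cl2/H2O) gives cis-octahydro-4H-inden-4-one F6. Acid-mediated bromination at the more substituted α-carbon (Br2, AcOH) gives 3a-bromooctahydro-4H-inden-4-one F7, and dehydrobromination (Li2CO3, LiBr, DMF, 120 °C) gives 6, where the route is rejoined.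

Further compounds
F1 | step 3 | racemic cis-3a,7a-dimethyloctahydro-4H-inden-4-one | O=C1CCC[C@@]2(C)CCC[C@@]12C.O=C1CCC[C@]2(C)CCC[C@]12C
F2 | step 3 | (3aR,4R,7aR)-3a,7a-dimethyloctahydro-1H-inden-4-ol | O[C@@H]1CCC[C@@]2(C)CCC[C@@]12C
F3 | step 3 | (3aS,4R,7aS)-3a,7a-dimethyloctahydro-1H-inden-4-ol | O[C@@H]1CCC[C@]2(C)CCC[C@]12C
F4 | step 11 | C5 spiro-epoxide of the cyclic ketal (epoxide O lower face, CH2 upper face) | CO[C@@]12OC(C)(C)C[C@@H]1[C@@]4(CO4)C[C@@]3(C)CCC[C@@]23C
F5 | step 2 | cis-octahydro-1H-inden-4-ol (racemic, carbinol epimers) | OC1CCC[C@H]2CCC[C@@H]12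
F6 | step 2 | cis-octahydro-4H-inden-4-one (racemic) | O=C1CCC[C@H]2CCC[C@@H]12
F7 | step 2 | 3a-bromooctahydro-4H-inden-4-one (mixture of stereoisomers) | O=C1CCCC2CCCC12Br
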